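**Retrosynthetic overview**
1. One global hydride reduction unmasks the target from its triacetate C9-aldehyde, which already carries all three stereocentres.
2. Key disconnection: both new bonds of ring B at once (C8–C8' and C7'–aryl C2), leading back to O-acetyl dihydrosinapaldehyde and (E)-coniferyl diacetate.
3. Forward: one-electron oxidation of a chiral enamine gives a C8 radical that couples to C8' of the coniferyl olefin. A second oxidation gives the C7' quinone-methide-type cation, which the syringyl ring captures. This is the bond order of the plant pathway: radical 8–8' coupling, then quinone-methide arylation.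
4. Only one ring is formed (ring B, the saturated ring of the tetralin); both arenes are bought.
5. The aldehyde comes from a Heck reaction of acetylated 4-bromosyringol with allyl alcohol. The olefin comes from allylic C–H acetoxylation of eugenyl acetate.

Assumption: lignan numbering (syringyl unit C1–C9, guaiacyl unit C1'–C9') is used for mechanisms and tetralin numbering for names; the oxidant [Fe(phen)3](SbF6)3 (phen = 1,10-phenanthroline, trivalent iron) and the imidazolidinone salt count as reagents, not as steps.

**Step 1**
Reactants: 1 4-bromo-2,6-dimethoxyphenol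
Product: 2 4-bromo-2,6-dimethoxyphenyl acetate
Conditions: Ac2O (1.5 equiv), pyridine, DMAP (5 mol %), CH2Cl2, 0 °C to rt
Reagents that add atoms: acetic anhydride, CC(=O)OC(C)=O
Why: DMAP-catalysed O-acylation of the hindered phenol gives an acetate that makes the ring harder to oxidise in step 4, survives steps 2 and 4 and is removed in the final hydride step; no stereocentre is formed.

**Step 2**
Reactants: 2 4-bromo-2,6-dimethoxyphenyl acetate, 3 allyl alcohol
Product: 5 3-(4-acetoxy-3,5-dimethoxyphenyl)propanal, via enol 4 (not isolated)
Conditions: 3 (1.5 equiv), Pd(OAc)2 (3 mol %), P(o-tol)3 (6 mol %), n-Bu4NCl (1 equiv), NaHCO3 (2.5 equiv), DMF, 80 °C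
Reagents that add atoms: none
Why: In this Heck reaction with an allylic alcohol (Jeffery conditions), zerovalent palladium inserts into C–Br, carbopalladation occurs at the terminal alkene carbon and β-hydride elimination towards the carbinol carbon gives enol 4, which tautomerises to the saturated aldehyde, while the mild solid base leaves the aryl acetate intact; no stereocentre is formed.

**Step 3**
Reactants: 6 eugenyl acetate (4-allyl-2-methoxyphenyl acetate)
Product: 7 (E)-coniferyl diacetate
Conditions: Pd(OAc)2 (10 mol %), 1,4-benzoquinone (2 equiv), DMSO/AcOH 1:1, 40 °C, 48 h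
Reagents that add atoms: acetic acid, CC(=O)O
Why: In this Pd-catalysed allylic C–H acetoxylation, sulfoxide-promoted C–H cleavage by divalent palladium gives a π-allyl complex that acetate attacks at the unhindered terminus, conjugation with the arene makes the linear E-cinnamyl acetate the dominant product, and benzoquinone reoxidises zerovalent palladium; only the E-alkene geometry is set.

**Step 4**
Reactants: 5 3-(4-acetoxy-3,5-dimethoxyphenyl)propanal, 7 (E)-coniferyl diacetate
Product: 10 [(1S,2R,3R)-7-acetoxy-1-(4-acetoxy-3-methoxyphenyl)-3-formyl-6,8-dimethoxy-1,2,3,4-tetrahydronaphthalen-2-yl]methyl acetate, via enamine 8 (not isolated), via benzylic cation 9 (not isolated)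
Conditions: 7 (3 equiv, excess recovered), (2S,5S)-5-benzyl-2-tert-butyl-3-methylimidazolidin-4-one·TFA (20 mol %), [Fe(phen)3](SbF6)3 (2.2 equiv), Na2HPO4 (2.5 equiv), acetone, −30 °C, 24 h
Reagents that add atoms: none
Why: Proposed new method: the organo-SOMO radical–polar crossover [4+2] (closest known reaction type: the imidazolidinone/[Fe(phen)3]3+ cycloaddition of 3-arylpropanals with styrenes) is extended to a β-substituted, γ-oxygenated styrene, as follows: trivalent iron oxidises only E-enamine 8 (the acetylated arenes and olefin 7 lie well above its potential) to a 3π radical cation whose Re face is covered by the catalyst benzyl group, so C8' of 7 bonds to the Si face (C3 = R) with regiochemistry fixed by benzylic-radical formation; a staggered open transition state places the C8' hydrogen between the iminium and syringylmethyl arms, the styryl carbon anti to the iminium and CH2OAc anti to the syringylmethyl arm (8,8'-trans, C2 = R); a second electron transfer gives the O-acetyl quinone-methide-type cation 9, which the doubly OMe-activated ring carbon captures through a chair-like transition state with all substituents equatorial (C1 = S); iminium hydrolysis then releases 10 and the catalyst.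

**Step 5**
Reactants: 10 triacetoxy aldehyde
Product: 11 (+)-8-methoxyisolariciresinol
Conditions: LiAlH4 (5 equiv), THF, 0 °C to rt; aq. NH4Cl work-up
Reagents that add atoms: none
Why: LiAlH4 hydride reduction turns the aldehyde into the C9 primary alcohol and cleaves the alkyl acetate and both aryl acetates in the same operation, and because carbonyl addition is far faster than enolisation and the formyl group is already equatorial, none of the three stereocentres is touched.

**Compound list**
1 | 4-bromo-2,6-dimethoxyphenol | COc1cc(Br)cc(OC)c1O | starting material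
2 | 4-bromo-2,6-dimethoxyphenyl acetate | COc1cc(Br)cc(OC)c1OC(C)=O | intermediate
3 | allyl alcohol (prop-2-en-1-ol) | C=CCO | starting material
4 | 4-(3-hydroxyprop-2-en-1-yl)-2,6-dimethoxyphenyl acetate (enol, alkene geometry undefined) | COc1cc(CC=CO)cc(OC)c1OC(C)=O | intermediate
5 | 3-(4-acetoxy-3,5-dimethoxyphenyl)propanal (O-acetyl dihydrosinapaldehyde) | COc1cc(CCC=O)cc(OC)c1OC(C)=O | intermediate
6 | eugenyl acetate (4-allyl-2-methoxyphenyl acetate) | COc1cc(CC=C)ccc1OC(C)=O | starting material
7 | (E)-coniferyl diacetate, (E)-3-(4-acetoxy-3-methoxyphenyl)prop-2-en-1-yl acetate | COc1cc(/C=C/COC(C)=O)ccc1OC(C)=O | intermediate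
8 | (E)-enamine of 5 on N1 of (2S,5S)-5-benzyl-2-tert-butyl-3-methylimidazolidin-4-one | COc1cc(C/C=C/N2[C@H](C(C)(C)C)N(C)C(=O)[C@@H]2Cc3ccccc3)cc(OC)c1OC(C)=O | intermediate
9 | (8R,8'R) open-chain 8–8' adduct, C9 as the imidazolidinone iminium and C7' as the 4-acetoxy-3-methoxybenzyl cation (dication, SbF6 salts) | COc1cc(C[C@@H](C=[N+]2[C@H](C(C)(C)C)N(C)C(=O)[C@@H]2Cc3ccccc3)[C@H](COC(C)=O)[CH+]c4ccc(OC(C)=O)c(OC)c4)cc(OC)c1OC(C)=O | intermediate
10 | [(1S,2R,3R)-7-acetoxy-1-(4-acetoxy-3-methoxyphenyl)-3-formyl-6,8-dimethoxy-1,2,3,4-tetrahydronaphthalen-2-yl]methyl acetate (1,2-trans, 2,3-trans) | COc1cc([C@H]2c3c(cc(OC)c(OC(C)=O)c3OC)C[C@@H](C=O)[C@@H]2COC(C)=O)ccc1OC(C)=O | intermediate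
11 | (+)-8-methoxyisolariciresinol, (1S,2R,3R)-1-(4-hydroxy-3-methoxyphenyl)-2,3-bis(hydroxymethyl)-6,8-dimethoxy-1,2,3,4-tetrahydronaphthalen-7-ol | COc1cc([C@H]2c3c(cc(OC)c(O)c3OC)C[C@@H](CO)[C@@H]2CO)ccc1O | target

**Total step count:** 5. **Longest linear sequence:** 4 (steps 1, 2, 4, 5).

**Three steps most likely to fail**

1. Step 4.
   - Failure modes:
     - The 1,2-disubstituted, inductively deactivated olefin 7 may add too slowly, so that enamine homocoupling wins.
     - The simple diastereoselectivity at C8' may be modest. The 2,3-cis isomer must then be removed by chromatography, not epimerised, because epimerisation would erode the ee.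
     - Cation 9 may be intercepted by the C9' acetate or by water.
     - If the sense of induction proved opposite, the (2R,5R) catalyst is equally available.
   - Fallback: it sets out from 5 and comes back at 11, and makes the two bonds one at a time by polar chemistry. Aldehyde 5 is α-cyanomethylated with BrCH2CN under photoredox–enamine catalysis (Ru(bpy)3Cl2, an imidazolidinone of the same facial sense, 2,6-lutidine, DMSO, visible light) to (3R)-4-(4-acetoxy-3,5-dimethoxyphenyl)-3-formylbutanenitrile F1. NaBH4 in MeOH at 0 °C gives (3R)-4-(4-acetoxy-3,5-dimethoxyphenyl)-3-(hydroxymethyl)butanenitrile F2. Hot aqueous HCl hydrolyses the nitrile and the aryl acetate and closes (4R)-4-(4-hydroxy-3,5-dimethoxybenzyl)dihydrofuran-2(3H)-one F3. Its dianion (LiN(SiMe3)2, 2.2 equiv, THF, −78 °C) adds to commercial 3-methoxy-4-(methoxymethoxy)benzaldehyde anti to the benzyl group. This gives (3S,4R)-4-(4-hydroxy-3,5-dimethoxybenzyl)-3-{hydroxy[3-methoxy-4-(methoxymethoxy)phenyl]methyl}dihydrofuran-2(3H)-one F4, whose two carbinol epimers are both usable. TFA in CH2Cl2 removes the MOM group and ionises the benzylic alcohol to the p-quinone methide, and the syringyl ring closes onto it to give the (7'S,8R,8'R)-8-methoxy-α-conidendrin-type aryltetralin lactone F5. LiAlH4 in THF opens the lactone to 11.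

2. Step 3.
   - Failure modes: low conversion at 40 °C, some branched acetate or methyl ketone, and slow reoxidation of palladium.
   - Fallback: it sets out from 6 and comes back at 7, and replaces C–H oxidation by alkene transposition and metathesis. RuHCl(CO)(PPh3)3 (0.5 mol %, toluene, 80 °C) isomerises 6 to (E)-isoeugenyl acetate F6. Cross-metathesis with (Z)-but-2-ene-1,4-diyl diacetate (second-generation Hoveyda–Grubbs catalyst, 3 mol %, CH2Cl2, 40 °C) then exchanges the propenyl terminus for the acetoxymethyl-bearing one and gives 7 as the E-isomer.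

3. Step 2.
   - Failure modes: sluggish oxidative addition into the electron-rich bromide, branched aldehyde or cinnamyl alcohol by-products, and acetyl transfer from 2 to allyl alcohol at 80 °C.
   - Fallback: it sets out from 2 and comes back at 5, and brings in the three-carbon chain as a masked nucleophile. Negishi coupling of 2 with commercial [2-(1,3-dioxolan-2-yl)ethyl]zinc bromide (Pd(OAc)2 2 mol %, SPhos 4 mol %, THF, 50 °C; esters are tolerated) gives 4-[2-(1,3-dioxolan-2-yl)ethyl]-2,6-dimethoxyphenyl acetate F7. Brief treatment with 1 M HCl in acetone at rt frees aldehyde 5 without touching the aryl acetate.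

**Further compounds**
F1 | step 4 | (3R)-4-(4-acetoxy-3,5-dimethoxyphenyl)-3-formylbutanenitrile | COc1cc(C[C@@H](C=O)CC#N)cc(OC)c1OC(C)=O
F2 | step 4 | (3R)-4-(4-acetoxy-3,5-dimethoxyphenyl)-3-(hydroxymethyl)butanenitrile | COc1cc(C[C@@H](CO)CC#N)cc(OC)c1OC(C)=O
F3 | step 4 | (4R)-4-(4-hydroxy-3,5-dimethoxybenzyl)dihydrofuran-2(3H)-one | COc1cc(C[C@H]2COC(=O)C2)cc(OC)c1O
F4 | step 4 | (3S,4R)-4-(4-hydroxy-3,5-dimethoxybenzyl)-3-{hydroxy[3-methoxy-4-(methoxymethoxy)phenyl]methyl}dihydrofuran-2(3H)-one (carbinol epimers) | COc1cc(C[C@H]2COC(=O)[C@@H]2C(O)c3ccc(OCOC)c(OC)c3)cc(OC)c1O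
F5 | step 4 | (7'S,8R,8'R)-8-methoxy-α-conidendrin-type aryltetralin lactone | COc1cc([C@H]2c3c(cc(OC)c(O)c3OC)C[C@H]4COC(=O)[C@H]24)ccc1O
F6 | step 3 | (E)-isoeugenyl acetate | COc1cc(/C=C/C)ccc1OC(C)=O
F7 | step 2 | 4-[2-(1,3-dioxolan-2-yl)ethyl]-2,6-dimethoxyphenyl acetate | COc1cc(CCC2OCCO2)cc(OC)c1OC(C)=O
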